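**Retrosynthetic overview**
1. The target comes from global desilylation of a bis-silyl ether. The first cut is the C7–aryl bond, made by a Ni/Cr-catalysed asymmetric coupling of an aryl iodide with an (S)-α-aryloxy aldehyde. This step sets 7R.
2. The aldehyde comes from the methyl ester. The C8–O(aryl) bond is made by Mitsunobu inversion of a D-serine-derived (R)-glycerate with 4-allyl-2,6-dimethoxyphenol. This step sets 8S.
3. The aryl iodide comes from silylated 2,6-dimethoxyphenol by Ir-catalysed C–H borylation and Cu-catalysed iodination. The allylphenol comes from the same phenol by O-allylation and para-Claisen rearrangement.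
4. 2,6-Dimethoxyphenol comes from resorcinol by methylation, directed lithiation, borylation and oxidation.
5. No ring is formed. Both benzene rings are brought in as resorcinol.

Assumption: the SMILES reads as (7R,8S), the erythro (anti) isomer. The (R)-antipode of the sulfonamide–oxazoline ligand L* is taken as the one matched to Re-face aryl transfer, to be confirmed by one trial with each antipode.

**Step 1**
Reactants: 1 resorcinol
Product: 2 1,3-dimethoxybenzene
Conditions: MeI (2.5 equiv), K2CO3, acetone, reflux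
Reagents that add atoms: methyl iodide, CI
Why: Williamson O-methylation of both phenoxides with a soft base in acetone gives the dimethyl ether cleanly.

**Step 2**
Reactants: 2 1,3-dimethoxybenzene
Product: 5 2,6-dimethoxyphenol, via 2-lithio-1,3-dimethoxybenzene 3 (not isolated), via dimethyl (2,6-dimethoxyphenyl)boronate 4 (not isolated)
Conditions: n-BuLi, THF, 0 °C to rt; B(OMe)3, −78 °C to rt; AcOH, 30% H2O2, 0 °C
Reagents that add atoms: hydrogen peroxide, OO
Why: Directed ortho-metalation occurs only at the C–H flanked by both methoxy groups, and borylation followed by peroxide-induced aryl B-to-O migration puts the hydroxyl there.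

**Step 3**
Reactants: 5 2,6-dimethoxyphenol
Product: 6 (2,6-dimethoxyphenoxy)triisopropylsilane
Conditions: TIPSOTf, 2,6-lutidine, CH2Cl2, 0 °C to rt
Reagents that add atoms: triisopropylsilyl triflate, CC(C)[Si](C(C)C)(C(C)C)OS(=O)(=O)C(F)(F)F
Why: Silyl ether protection with the reactive triflate overcomes the two ortho substituents and gives a fluoride-labile group that can be removed later without acid or hydrogen.

**Step 4**
Reactants: 6 (2,6-dimethoxyphenoxy)triisopropylsilane
Product: 7 2-[3,5-dimethoxy-4-(triisopropylsilyloxy)phenyl]-4,4,5,5-tetramethyl-1,3,2-dioxaborolane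
Conditions: [Ir(OMe)(cod)]2 (1.5 mol %), dtbpy (3 mol %), B2pin2 (1.0 equiv), THF, 80 °C
Reagents that add atoms: bis(pinacolato)diboron, CC1(C)OB(OC1(C)C)B1OC(C)(C)C(C)(C)O1
Why: Iridium-catalysed aromatic C–H borylation is sterically controlled, and the C–H para to the silyloxy group is the only one without an ortho substituent.

**Step 5**
Reactants: 7 2-[3,5-dimethoxy-4-(triisopropylsilyloxy)phenyl]-4,4,5,5-tetramethyl-1,3,2-dioxaborolane
Product: 8 (4-iodo-2,6-dimethoxyphenoxy)triisopropylsilane
Conditions: CuI (10 mol %), 1,10-phenanthroline (20 mol %), KI (1.5 equiv), MeOH/H2O 4:1, air, 80 °C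
Reagents that add atoms: potassium iodide, [K+].[I-]
Why: Copper-catalysed aerobic iododeboronation (Chan–Lam type) replaces boron ipso, so it keeps a regiochemistry that electrophilic iodination, directed ortho/para to OMe, would not give.

**Step 6**
Reactants: 5 2,6-dimethoxyphenol; 9 allyl bromide
Product: 10 2-(allyloxy)-1,3-dimethoxybenzene
Conditions: K2CO3, acetone, reflux
Reagents that add atoms: none
Why: Williamson etherification of the phenoxide with a reactive allylic halide.

**Step 7**
Reactants: 10 2-(allyloxy)-1,3-dimethoxybenzene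
Product: 13 4-allyl-2,6-dimethoxyphenol, via ortho-dienone 11 (not isolated), via para-dienone 12 (not isolated)
Conditions: PhNEt2, 200 °C, sealed tube, Ar
Reagents that add atoms: none
Why: In this para-Claisen rearrangement both ortho positions are blocked, so the [3,3] shift is followed by a Cope [3,3] shift to the para position and tautomerisation to the phenol.

**Step 8**
Reactants: 14 D-serine
Product: 17 (R)-glyceric acid, via diazonium carboxylate 15 (not isolated), via alpha-lactone 16 (not isolated)
Conditions: NaNO2, 1 M aq H2SO4, 0 °C to rt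
Reagents that add atoms: water, O
Why: Diazotisation of an α-amino acid goes with net retention, because the carboxylate displaces N2 with inversion and water opens the lactone with a second inversion, so the R centre is kept.

**Step 9**
Reactants: 17 (R)-glyceric acid
Product: 18 methyl (R)-2,3-dihydroxypropanoate
Conditions: MeOH, Amberlyst-15 (H+), reflux
Reagents that add atoms: methanol, CO
Why: Fischer esterification in excess methanol does not touch the stereocentre.

**Step 10**
Reactants: 18 methyl (R)-2,3-dihydroxypropanoate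
Product: 19 methyl (R)-3-(tert-butyldiphenylsilyloxy)-2-hydroxypropanoate
Conditions: TBDPSCl (1.05 equiv), Et3N, DMAP (cat.), CH2Cl2, 0 °C to rt
Reagents that add atoms: tert-butyldiphenylsilyl chloride, CC(C)(C)[Si](Cl)(c1ccccc1)c1ccccc1
Why: In this selective silyl protection the bulky chlorosilane takes the primary hydroxyl and leaves the less nucleophilic α-hydroxy ester OH free.

**Step 11**
Reactants: 19 methyl (R)-3-(tert-butyldiphenylsilyloxy)-2-hydroxypropanoate; 13 4-allyl-2,6-dimethoxyphenol
Product: 20 methyl (S)-2-(4-allyl-2,6-dimethoxyphenoxy)-3-(tert-butyldiphenylsilyloxy)propanoate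
Conditions: PPh3, DIAD, toluene, 0 °C to rt
Reagents that add atoms: none
Why: In the Mitsunobu etherification the phenoxide displaces the activated α-hydroxy ester oxygen by SN2 with clean inversion (R to S), which sets C8 of the target.

**Step 12**
Reactants: 20 methyl (S)-2-(4-allyl-2,6-dimethoxyphenoxy)-3-(tert-butyldiphenylsilyloxy)propanoate
Product: 22 (S)-2-(4-allyl-2,6-dimethoxyphenoxy)-3-(tert-butyldiphenylsilyloxy)propanal, via aluminium hemiacetal 21 (not isolated)
Conditions: DIBAL-H (1.1 equiv), CH2Cl2, −78 °C; aq Rochelle salt; used crude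
Reagents that add atoms: none
Why: In this partial ester reduction the α-oxygen-stabilised tetrahedral aluminium adduct survives at −78 °C and collapses only on work-up, and the allyl group is inert at this temperature.

**Step 13**
Reactants: 22 (S)-2-(4-allyl-2,6-dimethoxyphenoxy)-3-(tert-butyldiphenylsilyloxy)propanal; 8 (4-iodo-2,6-dimethoxyphenoxy)triisopropylsilane
Product: 24 (1R,2S)-2-(4-allyl-2,6-dimethoxyphenoxy)-3-(tert-butyldiphenylsilyloxy)-1-[3,5-dimethoxy-4-(triisopropylsilyloxy)phenyl]propan-1-ol, via zirconocene alkoxide 23 (not isolated)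
Conditions: CrCl2 (10 mol %), L* = (R)-N-[2-(4-tert-butyl-4,5-dihydrooxazol-2-yl)-6-methylphenyl]methanesulfonamide (11 mol %), proton sponge (11 mol %), NiCl2·neocuproine (3 mol %), Mn (2 equiv), Cp2ZrCl2 (1.1 equiv), LiCl, MeCN, rt; aq NaHCO3 work-up
Reagents that add atoms: none
Why: Proposed new method: a ligand-controlled catalytic asymmetric Ni/Cr aryl–aldehyde coupling in which Ni(0) inserts into the unhindered C–I bond of 8, the aryl group passes to the chiral sulfonamide–Cr(III) centre, and this non-basic aryl–Cr species adds to the Cr-bound aldehyde on its Re face, anti to the C8–OAr bond (polar Felkin–Anh preference reinforced by the matched ligand), forming the C7–aryl bond and setting 7R without enolising C8 or touching the allyl group, while Cp2ZrCl2 releases Cr from the alkoxide and Mn returns Cr(III) to Cr(II); the closest known reaction types are the catalytic asymmetric Nozaki–Hiyama–Kishi alkenylation of α-alkoxy aldehydes with this ligand class and the racemic CrCl2/Ni arylation of aldehydes, whereas asymmetric aryl transfer and α-aryloxy aldehydes as partners have not been shown.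

**Step 14**
Reactants: 24 (1R,2S)-2-(4-allyl-2,6-dimethoxyphenoxy)-3-(tert-butyldiphenylsilyloxy)-1-[3,5-dimethoxy-4-(triisopropylsilyloxy)phenyl]propan-1-ol
Product: 25 (1R,2S)-2-(4-allyl-2,6-dimethoxyphenoxy)-1-(4-hydroxy-3,5-dimethoxyphenyl)propane-1,3-diol
Conditions: TBAF (2.5 equiv), AcOH (2.5 equiv), THF, 0 °C to rt
Reagents that add atoms: none
Why: Fluoride desilylation cleaves both Si–O bonds, and the acetic acid buffer keeps the freed phenol protonated, so no quinone methide forms and C7 is not scrambled.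

**Compound list**
1 | resorcinol (benzene-1,3-diol) | Oc1cccc(O)c1 | starting material
2 | 1,3-dimethoxybenzene | COc1cccc(OC)c1 | intermediate
3 | 2-lithio-1,3-dimethoxybenzene | [Li]c1c(OC)cccc1OC | intermediate
4 | dimethyl (2,6-dimethoxyphenyl)boronate | COB(OC)c1c(OC)cccc1OC | intermediate
5 | 2,6-dimethoxyphenol | COc1cccc(OC)c1O | intermediate
6 | (2,6-dimethoxyphenoxy)triisopropylsilane | COc1cccc(OC)c1O[Si](C(C)C)(C(C)C)C(C)C | intermediate
7 | 2-[3,5-dimethoxy-4-(triisopropylsilyloxy)phenyl]-4,4,5,5-tetramethyl-1,3,2-dioxaborolane | COc1cc(B2OC(C)(C)C(C)(C)O2)cc(OC)c1O[Si](C(C)C)(C(C)C)C(C)C | intermediate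
8 | (4-iodo-2,6-dimethoxyphenoxy)triisopropylsilane | COc1cc(I)cc(OC)c1O[Si](C(C)C)(C(C)C)C(C)C | intermediate
9 | allyl bromide | C=CCBr | starting material
10 | 2-(allyloxy)-1,3-dimethoxybenzene | C=CCOc1c(OC)cccc1OC | intermediate
11 | 6-allyl-2,6-dimethoxycyclohexa-2,4-dien-1-one (ortho-dienone, racemic) | C=CCC1(OC)C=CC=C(OC)C1=O | intermediate
12 | 4-allyl-2,6-dimethoxycyclohexa-2,5-dien-1-one (para-dienone) | C=CCC1C=C(OC)C(=O)C(OC)=C1 | intermediate
13 | 4-allyl-2,6-dimethoxyphenol | C=CCc1cc(OC)c(O)c(OC)c1 | intermediate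
14 | D-serine, (R)-2-amino-3-hydroxypropanoic acid | N[C@H](CO)C(=O)O | starting material
15 | (R)-2-diazonio-3-hydroxypropanoate | N#[N+][C@H](CO)C(=O)[O-] | intermediate
16 | (S)-3-(hydroxymethyl)oxiran-2-one (alpha-lactone) | O1[C@@H](CO)C1=O | intermediate
17 | (R)-glyceric acid, (R)-2,3-dihydroxypropanoic acid | O[C@H](CO)C(=O)O | intermediate
18 | methyl (R)-2,3-dihydroxypropanoate | O[C@H](CO)C(=O)OC | intermediate
19 | methyl (R)-3-(tert-butyldiphenylsilyloxy)-2-hydroxypropanoate | O[C@H](CO[Si](c1ccccc1)(c1ccccc1)C(C)(C)C)C(=O)OC | intermediate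
20 | methyl (S)-2-(4-allyl-2,6-dimethoxyphenoxy)-3-(tert-butyldiphenylsilyloxy)propanoate | C=CCc1cc(OC)c(O[C@@H](CO[Si](c2ccccc2)(c2ccccc2)C(C)(C)C)C(=O)OC)c(OC)c1 | intermediate
21 | diisobutylaluminium methyl hemiacetal of 22 (acetal carbon undefined, C2 S) | C=CCc1cc(OC)c(O[C@@H](CO[Si](c2ccccc2)(c2ccccc2)C(C)(C)C)C(OC)O[Al](CC(C)C)CC(C)C)c(OC)c1 | intermediate
22 | (S)-2-(4-allyl-2,6-dimethoxyphenoxy)-3-(tert-butyldiphenylsilyloxy)propanal | C=CCc1cc(OC)c(O[C@@H](CO[Si](c2ccccc2)(c2ccccc2)C(C)(C)C)C=O)c(OC)c1 | intermediate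
23 | chloridozirconocene (1R,2S)-alkoxide of 24 | C=CCc1cc(OC)c(O[C@@H](CO[Si](c2ccccc2)(c2ccccc2)C(C)(C)C)[C@H]([O-])c2cc(OC)c(O[Si](C(C)C)(C(C)C)C(C)C)c(OC)c2)c(OC)c1.[Zr+4].[Cl-].c1cc[cH-]c1.c1cc[cH-]c1 | intermediate
24 | (1R,2S)-2-(4-allyl-2,6-dimethoxyphenoxy)-3-(tert-butyldiphenylsilyloxy)-1-[3,5-dimethoxy-4-(triisopropylsilyloxy)phenyl]propan-1-ol | C=CCc1cc(OC)c(O[C@@H](CO[Si](c2ccccc2)(c2ccccc2)C(C)(C)C)[C@H](O)c2cc(OC)c(O[Si](C(C)C)(C(C)C)C(C)C)c(OC)c2)c(OC)c1 | intermediate
25 | (1R,2S)-2-(4-allyl-2,6-dimethoxyphenoxy)-1-(4-hydroxy-3,5-dimethoxyphenyl)propane-1,3-diol (CNP0419292.1, erythro) | C=CCc1cc(OC)c(O[C@@H](CO)[C@H](O)c2cc(OC)c(O)c(OC)c2)c(OC)c1 | target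

**Step count**
Total step count: 14.
Longest linear sequence: 8 steps (1, 2, 6, 7, 11, 12, 13, 14). The iodide branch (1, 2, 3, 4, 5, 13, 14) and the serine branch (8 to 14) have 7 steps each.

**Steps most likely to fail**

Step 13 (the proposed new coupling). Aryl transfer from Ni to Cr may be slow for this electron-rich iodide. Biaryl homocoupling may compete, and ligand control over the aldehyde face is untested.
- The fallback uses known chemistry. It sets out from ester 20 and iodide 8 and comes back at 24. C7 is then set by hydride delivery instead of aryl delivery.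
- Ester 20 is treated with MeNH(OMe)·HCl and i-PrMgCl (THF, −20 °C) to give the Weinreb amide (S)-2-(4-allyl-2,6-dimethoxyphenoxy)-3-(tert-butyldiphenylsilyloxy)-N-methoxy-N-methylpropanamide F1.
- Iodide 8 undergoes iodine–magnesium exchange with i-PrMgCl·LiCl (THF, 0 °C) to give [3,5-dimethoxy-4-(triisopropylsilyloxy)phenyl]magnesium chloride F2.
- Adding F2 to F1 gives the ketone (S)-2-(4-allyl-2,6-dimethoxyphenoxy)-3-(tert-butyldiphenylsilyloxy)-1-[3,5-dimethoxy-4-(triisopropylsilyloxy)phenyl]propan-1-one F3.
- Chelation-controlled reduction of F3 with Zn(BH4)2 (Et2O, −40 °C) brings hydride in from the side of the C8 hydrogen of the carbonyl/aryloxy zinc chelate. This gives the anti (1R,2S) alcohol 24.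

Step 12. The ester may be over-reduced, and the α-aryloxy aldehyde may epimerise during handling.
- The fallback sets out from 20 and comes back at 22.
- Ester 20 is reduced fully with LiBH4 (THF, 0 °C) to the stable, purifiable alcohol (R)-2-(4-allyl-2,6-dimethoxyphenoxy)-3-(tert-butyldiphenylsilyloxy)propan-1-ol F4.
- F4 is oxidised just before use under Parikh–Doering conditions (SO3·pyridine, DMSO, i-Pr2NEt, CH2Cl2, 0 °C) to 22, which is taken on without chromatography.

Step 11. The doubly ortho-substituted phenol may attack too slowly, so hydrazide alkylation or recovered alcohol may dominate.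
- The fallback sets out from 19 and 13 and comes back at 20.
- Alcohol 19 is converted with Tf2O and 2,6-lutidine (CH2Cl2, −78 °C) into methyl (R)-3-(tert-butyldiphenylsilyloxy)-2-(trifluoromethylsulfonyloxy)propanoate F5.
- F5 is displaced by 13 with K2CO3 in MeCN at 0 °C. This is a Williamson-type SN2 reaction with inversion and gives 20.

**Further compounds**
F1 | step 13 | (S)-2-(4-allyl-2,6-dimethoxyphenoxy)-3-(tert-butyldiphenylsilyloxy)-N-methoxy-N-methylpropanamide | C=CCc1cc(OC)c(O[C@@H](CO[Si](c2ccccc2)(c2ccccc2)C(C)(C)C)C(=O)N(C)OC)c(OC)c1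
F2 | step 13 | [3,5-dimethoxy-4-(triisopropylsilyloxy)phenyl]magnesium chloride | COc1cc([Mg]Cl)cc(OC)c1O[Si](C(C)C)(C(C)C)C(C)C
F3 | step 13 | (S)-2-(4-allyl-2,6-dimethoxyphenoxy)-3-(tert-butyldiphenylsilyloxy)-1-[3,5-dimethoxy-4-(triisopropylsilyloxy)phenyl]propan-1-one | C=CCc1cc(OC)c(O[C@@H](CO[Si](c2ccccc2)(c2ccccc2)C(C)(C)C)C(=O)c2cc(OC)c(O[Si](C(C)C)(C(C)C)C(C)C)c(OC)c2)c(OC)c1
F4 | step 12 | (R)-2-(4-allyl-2,6-dimethoxyphenoxy)-3-(tert-butyldiphenylsilyloxy)propan-1-ol | C=CCc1cc(OC)c(O[C@@H](CO[Si](c2ccccc2)(c2ccccc2)C(C)(C)C)CO)c(OC)c1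
F5 | step 11 | methyl (R)-3-(tert-butyldiphenylsilyloxy)-2-(trifluoromethylsulfonyloxy)propanoate | FC(F)(F)S(=O)(=O)O[C@H](CO[Si](c1ccccc1)(c1ccccc1)C(C)(C)C)C(=O)OC
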